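## Retrosynthetic overview
1. The piperidine is the only ring and is closed last. Cbz hydrogenolysis and intramolecular reductive amination (N1–C6) of an acyclic C20 amino-diketone do this, and the same H2 step saturates two chain alkynes and sets C6.
2. The C20 chain is cut at C8–C9 (side-chain C2'–C3'): conjugate alkynylation of a C1–C8 vinyl ketone with a C12 diynone.
3. The diynone comes from octa-1,7-diyne and methyl vinyl ketone by the same reaction type.
4. The key disconnection is C3–C4. N-Cbz-D-alaninal and AcI give an α-acetoxy iodide. Its α-acetoxyalkyl radical adds to divinyl ketone, which forms the C–C bond and sets C3 with the 3-O-acetyl group already in place.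
5. C2 is bought in with D-alaninol.

Assumption: the target is delivered as the free base, and compounds 1, 3, 7 and 8 are catalogue chemicals.

## Route

**Step 1**
Reactants: 1, N-Cbz-D-alaninol (benzyl [(2R)-1-hydroxypropan-2-yl]carbamate)
Product: 2, N-Cbz-D-alaninal (benzyl [(2R)-1-oxopropan-2-yl]carbamate)
Conditions: Dess–Martin periodinane (1.2 equiv), NaHCO3, CH2Cl2, 0 °C to rt, 1 h; Na2S2O3/NaHCO3 wash; dried and used crude the same day
Reagents that add atoms: none
Why: Dess–Martin oxidation is neutral and non-enolising, so the primary alcohol becomes the aldehyde without eroding the C2 (R) centre.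

**Step 2**
Reactants: 3, penta-1,4-dien-3-ol
Product: 4, penta-1,4-dien-3-one (divinyl ketone)
Conditions: activated MnO2 (15 equiv), CH2Cl2, rt, 3 h; filter, dry over 4 Å MS, titrate by 1H NMR, use the solution directly without inhibitor
Reagents that add atoms: none
Why: MnO2 oxidation of a bis-allylic alcohol is selective, and keeping the ketone in dilute solution avoids polymerisation.

**Step 3**
Reactants: 2, N-Cbz-D-alaninal
Product: 5, (2R)-2-{[(benzyloxy)carbonyl]amino}-1-iodopropyl acetate (about 1:1 epimers at the C–I carbon)
Conditions: AcI (1.05 equiv), CH2Cl2, 0 °C, 15 min, Ar, dark; no work-up, the solution is carried straight into step 4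
Reagents that add atoms: acetyl iodide, CC(=O)I (acetyl ends up on O, iodine on the former carbonyl carbon)
Why: Acyl iodide addition across an aliphatic aldehyde C=O (α-iodoalkyl ester formation) is fast and base-free, so C2 is not enolised, and the undefined C–I centre does not matter because it becomes a radical in the next step.

**Step 4 (key step)**
Reactants: 5, α-acetoxy iodide (solution from step 3); 4, divinyl ketone (4 equiv, solution from step 2)
Product: 6, (2R,3R)-2-{[(benzyloxy)carbonyl]amino}-6-oxooct-7-en-3-yl acetate
Conditions: (TMS)3SiH (1.5 equiv), Mn2(CO)10 (5 mol %), CH2Cl2, blue LEDs, −20 °C, 4 h; aq NaHCO3/Na2S2O3; chromatography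
Reagents that add atoms: none (the silane supplies only H, and iodine leaves as (TMS)3SiI)
Why: Proposed new method: Mn(CO)5•/(TMS)3Si• abstract iodine from the weak C–I bond of 5, the nucleophilic α-acetoxyalkyl (ketyl-surrogate) radical undergoes a reductive Giese addition to an unsubstituted terminus of excess 4, and the electrophilic α-keto radical takes H from (TMS)3SiH to carry the chain; C3 is set by 1,2-induction (C2–H eclipses C3–OAc to minimise A1,3 strain, the C–N bond aligns with the SOMO, the acceptor enters anti to NHCbz), giving the syn (2R,3R) isomer with an expected modest dr of about 3–4:1 and the minor epimer removed by chromatography; the closest known reaction types are the Mn2(CO)10/visible-light atom-transfer coupling of aldehyde-derived α-acetoxy iodides with alkynes and the silane-mediated Giese addition of alkyl iodides to vinyl ketones.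

**Step 5**
Reactants: 7, octa-1,7-diyne (3 equiv); 8, methyl vinyl ketone
Product: 9, dodeca-5,11-diyn-2-one
Conditions: Pd(OAc)2 (5 mol %), PMe3 (20 mol %), acetone, 60 °C, 24 h; excess 7 distilled off and recycled
Reagents that add atoms: none
Why: Pd-catalysed 1,4-addition of a terminal alkyne C–H to a vinyl ketone is neutral and tolerates the ketone, and the excess of diyne keeps the reaction at mono-addition.

**Step 6**
Reactants: 6, vinyl ketone; 9, dodeca-5,11-diyn-2-one (1.3 equiv)
Product: 10, (2R,3R)-2-{[(benzyloxy)carbonyl]amino}-6,19-dioxoicosa-9,15-diyn-3-yl acetate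
Conditions: Pd(OAc)2 (5 mol %), PMe3 (20 mol %), acetone, 50–60 °C, 24 h
Reagents that add atoms: none
Why: This is the same Pd-catalysed conjugate alkynylation, which completes the linear C20 skeleton under base-free conditions that leave the carbamate, the acetate, both ketones and C2/C3 untouched.

**Step 7**
Reactants: 10, diyne-dione
Product: 11, (−)-3-O-acetylspectaline, (2R,3R,6S)-2-methyl-6-(13-oxotetradecyl)piperidin-3-yl acetate
Conditions: H2 (3 atm), 10% Pd/C, EtOAc–AcOH 9:1 (0.02 M), rt, 16 h; filter; cold aq NaHCO3, extract
Reagents that add atoms: none
Why: In this tandem hydrogenation/hydrogenolysis/intramolecular reductive amination both alkynes are saturated, the Cbz group is cleaved and the amine condenses with the 1,5-related C6 ketone (the remote methyl ketone is inert to Pd/C, dilution disfavours intermolecular amination, and AcOH suppresses O→N acetyl shift), after which H2 adds to the Δ1-piperideine from the face opposite C2-Me and C3-OAc to give the all-cis product with C6 (S).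

## Compound list
1 | N-Cbz-D-alaninol | C[C@@H](NC(=O)OCc1ccccc1)CO | starting material
2 | N-Cbz-D-alaninal | C[C@@H](NC(=O)OCc1ccccc1)C=O | intermediate
3 | penta-1,4-dien-3-ol | C=CC(O)C=C | starting material
4 | divinyl ketone | C=CC(=O)C=C | intermediate
5 | (2R)-2-(Cbz-amino)-1-iodopropyl acetate (epimers at C–I) | C[C@@H](NC(=O)OCc1ccccc1)C(I)OC(C)=O | intermediate
6 | (2R,3R)-2-(Cbz-amino)-6-oxooct-7-en-3-yl acetate | C[C@@H](NC(=O)OCc1ccccc1)[C@H](OC(C)=O)CCC(=O)C=C | intermediate
7 | octa-1,7-diyne | C#CCCCCC#C | starting material
8 | methyl vinyl ketone | CC(=O)C=C | starting material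
9 | dodeca-5,11-diyn-2-one | CC(=O)CCC#CCCCCC#C | intermediate
10 | (2R,3R)-2-(Cbz-amino)-6,19-dioxoicosa-9,15-diyn-3-yl acetate | C[C@@H](NC(=O)OCc1ccccc1)[C@H](OC(C)=O)CCC(=O)CCC#CCCCCC#CCCC(C)=O | intermediate
11 | (−)-3-O-acetylspectaline | CC(=O)CCCCCCCCCCCC[C@H]1CC[C@@H](OC(C)=O)[C@@H](C)N1 | target

## Summary
Total steps: 7. Steps 3 and 4 are run in one flask without isolating 5.
Longest linear sequence: 5 (1 → 2 → 5 → 6 → 10 → 11).

Steps most likely to fail:
1. **Step 4.** The risks are modest dr, telomerisation of 4, and loss of the labile iodide 5 from step 3 through capture by the neighbouring carbamate before the radical forms.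
   Fallback: lock C2 and C3 in a ring.
   - Convert 1 to its N-protected 2,2-dimethyloxazolidine.
   - Generate the C5 (α-oxy) radical by HAT photocatalysis and add it to 4 anti to the C4 methyl. The trans-oxazolidine corresponds to the syn amino alcohol.
   - After acid unmasking and cyclisation, put the acetate on last.
2. **Step 6.** The risks are phosphine-induced oligomerisation of the functionalised vinyl ketone 6 and alkyne homodimerisation.
   Fallback: reverse the assembly order. Add 9 to excess 4 first, giving heptadec-1-ene-6,12-diyne-3,16-dione, and make the radical addition of 5 to that full-length vinyl ketone the last C–C bond formation.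
3. **Step 7.** The risk is O→N acetyl migration or acetate loss once the amine is freed.
   Fallback: carry the material deliberately to (−)-spectaline by hydrogenation followed by K2CO3/MeOH. Then acetylate oxygen selectively on the piperidinium hydrochloride (AcCl in AcOH), where the protonated nitrogen cannot react.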